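**Two ledgers.** A small charge, 15 mM in gamma, ended as 56.3% target and 43.3% substrate, and delta's large charge of 100 mM ended as 28.3% target and 71.8% substrate. Substrate is the limiting reagent here, so I added its entries. Gamma's books closed at 99.6% and delta's at 100%. At 3.00 min, with half of delta's charge fed, they closed at 50.2%. Within the scatter, then, two entries carried the ledger.

| flask | substrate | enzyme | remark | time |
|---|---|---|---|---|
| gamma | 15 mM (fed, over 6.0 min) | 2 µM | run made earlier |  |
| delta | 100 mM (fed, over 6.0 min) | 2 µM | run made earlier |  |
| grey | 10 mM (fed, over 6.0 min) | 2.0 µM |  | 6.0 min |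
| green | 20 mM (fed, over 6.0 min) | 2.0 µM |  | 6.0 min |
| ochre | 40 mM (fed, over 6.0 min) | 2.0 µM |  | 6.0 min |
| violet | 80 mM (fed, over 6.0 min) | 2.0 µM |  | 6.0 min |

| run | time / min | target / % | substrate / % |
|---|---|---|---|
| gamma | 1.33 | 12.7 | 9.4 |
| gamma | 2.50 | 24.3 | 16.8 |
| gamma | 4.00 | 39.0 | 28.1 |
| gamma | 5.00 | 48.2 | 35.9 |
| gamma | 6.00 | 56.3 | 43.3 |
| delta | 0.500 | 1.5 | 5.4 |
| delta | 0.833 | 4.0 | 10.3 |
| delta | 1.50 | 8.2 | 17.2 |
| delta | 3.00 | 14.7 | 35.5 |
| delta | 6.00 | 28.3 | 71.8 |

(standard deviation of a reading: 0.5 percentage points)

- "hardly changes" means that all values lie within two and a half points (for a concentration: within two and a half percent of the largest)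
- percentages count the whole charge, also what has not yet gone in

1. [target] at the end for grey, green, ochre, violet, in this order
2. how the row runs (falls, then rises / falls all the way / rises all the way / hardly changes / rises, then falls)

**One share.** Target's share of what had gone in changed little between these readings: in gamma 57.5% at 1.33 min and 56.5% at the end, and in delta 29.3% at 3.00 min and 28.3% at the end. A steady share means target forms at that share of the feed. I supposed that this rate also goes as substrate fraction over target fraction. Setting the two equal, the charge times the final target fraction squared, divided by the final substrate fraction, should stay constant at this enzyme charge and dosing time.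

**Balance charge.** Gamma gave 11.0 mM and delta 11.2 mM, although their charges differ greatly. I took the mean as the balance charge 11.1 mM, the charge times target fraction squared over substrate fraction.

**Joining ends.** Violet's charge is larger than the balance charge, so its target fraction should approach the square root of balance charge over charge, 37.2%, a high figure since it counts the whole charge as substrate. Grey's charge lies close to the balance charge, so neither end serves there. The quadratic joins them and gave me 6.35 mM for grey and 24.7 mM for violet.

**The forecast.** It read “strong competitive product inhibition” in the runs and gave 6.3 mM, 10.3 mM, 16.2 mM and 24.7 mM: rises all the way.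

**The flasks.** They gave 6.33 mM, 10.4 mM, 16.3 mM and 24.7 mM: rises all the way.

    substrate + enzyme → target + enzyme, rate k1*[substrate]*[enzyme]/(1 + ([substrate]/Km1) + ([target]/Kp1)) (6.70 mM, 0.250 mM, k = 89000 M⁻¹ s⁻¹)
    enzyme → spent catalyst (k = 0.0660 min⁻¹)
    target → over-reaction product (k = 2.60 × 10⁻⁴ min⁻¹)

**What stood.** The balance charge from the end states is 10.9 mM in grey and 11.0 mM in violet, beside my 11.1 mM. In grey, the enzyme's half-life of 11 min is longer than the 6.0 min feed, yet 32.7% of the catalyst was spent catalyst by the end. A run with enzyme shares differing between charges would have spoken against the forecast's single constant, but grey and violet each ended with 67.3% enzyme. By 60.0 min, violet held 1.91% enzyme, with 36.2% of its charge still substrate.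

(All runs come from a simulation with constants of no real substance, noise included.)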